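**Strategy.** The route rests on cutting the cyclopentane ring of the indane core at two bonds: the bond from the benzylic CH2 to the adjacent ring-fusion CH, and the bond from the arene carbon to the other ring-fusion CH. In the forward sense a palladium-catalysed (3+2) annulation joins an ortho-methyl aryl bromide (a 5-bromo-6-methylchroman-4-one, the ketone masking the chromene) to the strained alkene of an enantioenriched 3-aryl-4,4-dimethylcyclobutene by syn-arylpalladation, benzylic C–H palladation and reductive elimination. The step exploits the cyclobutane ring: its gem-dimethyl carbon leaves the alkylpalladium without a syn β-hydrogen, and its aryl-bearing stereocentre steers both new ring-fusion centres, cis to each other and anti to the catechol ring.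

Key step: step 9

Assumption: the keteniminium salt from the (S)-2-(methoxymethyl)pyrrolidine amide is taken to add to the styrene with the facial sense that gives the (R)-cyclobutanone; should the sense be the opposite, the (R)-auxiliary is used with no other change.

**Step 1**
Reactants: 1 2-bromo-4,6-dimethoxybenzaldehyde
Product: 2 1-bromo-3,5-dimethoxy-2-methylbenzene
Conditions: Et3SiH (3 equiv), TFA, CH2Cl2, 0 °C to rt
Reagents that add atoms: none
Why: Ionic hydrogenation, in which TFA ionises the aldehyde and then the benzylic alcohol to cations that the two methoxy groups stabilise and Et3SiH reduces, should give the methyl group without touching the C–Br bond.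

**Step 2**
Reactants: 2 1-bromo-3,5-dimethoxy-2-methylbenzene; 3 3-methylbut-2-enoyl chloride
Product: 6 5-bromo-7-methoxy-2,2,6-trimethylchroman-4-one, via aryl enone 4 (not isolated), via hydroxyaryl enone 5 (not isolated)
Conditions: AlCl3 (3 equiv), CH2Cl2, 0 °C to reflux; 1 M aq. HCl quench
Reagents that add atoms: none
Why: Friedel–Crafts acylation should occur at the free position that is para to one methoxy group and not flanked by two (the site preference known for formylation of 1-bromo-3,5-dimethoxybenzene), after which AlCl3 cleaves the methyl ether chelated to the new ketone and the phenol closes the pyranone ring by oxa-Michael addition.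

**Step 3**
Reactants: 7 3,4-dihydroxybenzaldehyde
Product: 8 3,4-bis(pivaloyloxy)benzaldehyde
Conditions: PivCl (2.2 equiv), Et3N, DMAP (cat.), CH2Cl2, 0 °C to rt
Reagents that add atoms: pivaloyl chloride, CC(C)(C)C(=O)Cl
Why: Esterification of both phenols gives hindered pivalates without α-hydrogens, which should mute the catechol through the later cationic, basic and palladium steps.

**Step 4**
Reactants: 8 3,4-bis(pivaloyloxy)benzaldehyde
Product: 9 3,4-bis(pivaloyloxy)styrene
Conditions: Ph3PCH3Br, KN(SiMe3)2, THF, −78 to 0 °C
Reagents that add atoms: methyltriphenylphosphonium bromide, C[P+](c1ccccc1)(c1ccccc1)c1ccccc1.[Br-]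
Why: Wittig methylenation, in which the ylide should react with the aldehyde far faster than with the hindered aryl pivalates at low temperature.

**Step 5**
Reactants: 10 2-methylpropanoyl chloride; 11 (S)-2-(methoxymethyl)pyrrolidine
Product: 12 1-[(2S)-2-(methoxymethyl)pyrrolidin-1-yl]-2-methylpropan-1-one
Conditions: Et3N, CH2Cl2, 0 °C to rt
Reagents that add atoms: none
Why: N-Acylation of the secondary amine (amide formation) places the chiral auxiliary on the isobutyryl unit.

**Step 6**
Reactants: 12 1-[(2S)-2-(methoxymethyl)pyrrolidin-1-yl]-2-methylpropan-1-one; 9 3,4-bis(pivaloyloxy)styrene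
Product: 15 (3R)-3-[3,4-bis(pivaloyloxy)phenyl]-2,2-dimethylcyclobutan-1-one, via keteniminium triflate 13 (not isolated), via cyclobutaniminium triflate 14 (not isolated)
Conditions: Tf2O, 2,4,6-collidine, ClCH2CH2Cl, −25 °C to 80 °C; then aq. NaHCO3, rt
Reagents that add atoms: water, O; triflic anhydride, O=S(=O)(OS(=O)(=O)C(F)(F)F)C(F)(F)F (counter-ion of 13 and 14 only)
Why: Ghosez keteniminium–alkene [2+2] cycloaddition, in which the iminium carbon bonds to the styrene CH2 and the CMe2 carbon to the benzylic carbon while the methoxymethyl arm of the auxiliary shields one face, should set the benzylic stereocentre as R before hydrolysis releases the ketone.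

**Step 7**
Reactants: 15 (3R)-3-[3,4-bis(pivaloyloxy)phenyl]-2,2-dimethylcyclobutan-1-one
Product: 16 (3R)-3-[3,4-bis(pivaloyloxy)phenyl]-4,4-dimethylcyclobut-1-en-1-yl trifluoromethanesulfonate
Conditions: KN(SiMe3)2, PhNTf2, THF, −78 °C (base added to ketone and PhNTf2)
Reagents that add atoms: N-phenylbis(trifluoromethanesulfonimide), O=S(=O)(N(c1ccccc1)S(=O)(=O)C(F)(F)F)C(F)(F)F
Why: Enolisation can occur only toward the CH2 side because the other α-carbon is quaternary, and O-sulfonylation of the potassium enolate gives the enol triflate with the stereocentre untouched.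

**Step 8**
Reactants: 16 (3R)-3-[3,4-bis(pivaloyloxy)phenyl]-4,4-dimethylcyclobut-1-en-1-yl trifluoromethanesulfonate
Product: 17 (3S)-3-[3,4-bis(pivaloyloxy)phenyl]-4,4-dimethylcyclobut-1-ene
Conditions: Pd(OAc)2 (5 mol%), PPh3, HCO2H, n-Bu3N, DMF, 40 °C
Reagents that add atoms: none
Why: Palladium-catalysed formate reduction of the enol triflate (oxidative addition, formate exchange, decarboxylation, C–H reductive elimination) should give the cyclobutene below the temperature of its electrocyclic ring opening, the descriptor changing from R to S only through a change of priorities.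

**Step 9**
Reactants: 6 5-bromo-7-methoxy-2,2,6-trimethylchroman-4-one; 17 (3S)-3-[3,4-bis(pivaloyloxy)phenyl]-4,4-dimethylcyclobut-1-ene
Product: 20 annulated chromanone bis-pivalate (the target skeleton with the pyran C4 as C=O, C3 as CH2 and both catechol oxygens pivaloylated), via cyclobutylpalladium bromide 18 (not isolated), via palladacycle 19 (not isolated)
Conditions: Pd(OAc)2 (10 mol%), PCy3·HBF4 (20 mol%), Cs2CO3, PivOH (30 mol%), toluene, 90 °C, 17 (2.5 equiv) added in portions
Reagents that add atoms: none
Why: Proposed new method: zerovalent palladium inserts into the C–Br bond of 6, the arylpalladium adds syn across the strained alkene of 17 to give 18, pivalate-assisted cleavage of a C–H bond of the neighbouring aryl methyl group gives palladacycle 19, and C(sp3)–C(sp3) reductive elimination closes the ring; the closest known reaction type is the palladium-catalysed annulation of ortho-alkyl aryl halides with norbornene to hexahydromethanofluorenes through benzylic C–H activation, which has not been shown with a monocyclic cyclobutene. The one new ring, the cyclopentane of the indane, is closed as an intermolecular (3+2) annulation, its first bond by migratory insertion and its second by reductive elimination from the six-membered palladacycle. Both new stereocentres, the two ring-fusion carbons, are controlled by the aryl-bearing stereocentre of 17: the arylpalladium approaches the alkene face anti to that aryl group and syn insertion makes the ring fusion cis. The insertion must place the aryl group on the alkene carbon next to the CH–aryl carbon and palladium on the carbon next to CMe2, which the neopentyl-type shielding of the latter carbon should secure; the resulting alkylpalladium cannot lose a β-hydride, since one β-carbon is quaternary and the only other β-hydrogen is anti to palladium. Site selectivity of the C–H cleavage is secured by the substrate, because the other ortho neighbour of the new aryl–C bond is the chromanone carbonyl carbon, which carries no hydrogen, and the catechol ring lies on the opposite face of the cyclobutane. The catalytic turnover has to outrun the thermal 4π ring opening of 17, hence the moderate temperature and the portionwise excess of 17.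

**Step 10**
Reactants: 20 annulated chromanone bis-pivalate
Product: 22 CNP0207533.1 (target), via chromanol 21 (not isolated)
Conditions: LiAlH4, THF, 0 °C to rt; then 4 M aq. HCl, THF, rt to 40 °C, under argon
Reagents that add atoms: none
Why: Hydride reduction of the chromanone with reductive cleavage of both aryl pivalates, followed by acid-catalysed E1 dehydration of the benzylic 4-chromanol (the standard chromanone-to-chromene sequence), should give the 2H-chromene and the free catechol without touching a stereocentre.

**Compound list**

1 | 2-bromo-4,6-dimethoxybenzaldehyde | O=Cc1c(Br)cc(OC)cc1OC | starting material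
2 | 1-bromo-3,5-dimethoxy-2-methylbenzene | Cc1c(Br)cc(OC)cc1OC | intermediate
3 | 3-methylbut-2-enoyl chloride | CC(C)=CC(=O)Cl | starting material
4 | 1-(2-bromo-4,6-dimethoxy-3-methylphenyl)-3-methylbut-2-en-1-one | COc1cc(OC)c(C(=O)C=C(C)C)c(Br)c1C | intermediate
5 | 1-(2-bromo-6-hydroxy-4-methoxy-3-methylphenyl)-3-methylbut-2-en-1-one | COc1cc(O)c(C(=O)C=C(C)C)c(Br)c1C | intermediate
6 | 5-bromo-7-methoxy-2,2,6-trimethylchroman-4-one | COc1cc2OC(C)(C)CC(=O)c2c(Br)c1C | intermediate
7 | 3,4-dihydroxybenzaldehyde | O=Cc1ccc(O)c(O)c1 | starting material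
8 | 3,4-bis(pivaloyloxy)benzaldehyde | CC(C)(C)C(=O)Oc1ccc(C=O)cc1OC(=O)C(C)(C)C | intermediate
9 | 3,4-bis(pivaloyloxy)styrene | C=Cc1ccc(OC(=O)C(C)(C)C)c(OC(=O)C(C)(C)C)c1 | intermediate
10 | 2-methylpropanoyl chloride | CC(C)C(=O)Cl | starting material
11 | (S)-2-(methoxymethyl)pyrrolidine | COC[C@@H]1CCCN1 | starting material
12 | 1-[(2S)-2-(methoxymethyl)pyrrolidin-1-yl]-2-methylpropan-1-one | CC(C)C(=O)N1CCC[C@H]1COC | intermediate
13 | (2S)-2-(methoxymethyl)-1-(2-methylprop-1-en-1-ylidene)pyrrolidinium triflate (keteniminium salt) | CC(C)=C=[N+]1CCC[C@H]1COC.[O-]S(=O)(=O)C(F)(F)F | intermediate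
14 | cyclobutaniminium triflate: N-[(3R)-3-[3,4-bis(pivaloyloxy)phenyl]-2,2-dimethylcyclobutylidene]-(2S)-2-(methoxymethyl)pyrrolidinium triflate | COC[C@@H]1CCC[N+]1=C1C[C@H](c2ccc(OC(=O)C(C)(C)C)c(OC(=O)C(C)(C)C)c2)C1(C)C.[O-]S(=O)(=O)C(F)(F)F | intermediate
15 | (3R)-3-[3,4-bis(pivaloyloxy)phenyl]-2,2-dimethylcyclobutan-1-one | O=C1C[C@H](c2ccc(OC(=O)C(C)(C)C)c(OC(=O)C(C)(C)C)c2)C1(C)C | intermediate
16 | (3R)-3-[3,4-bis(pivaloyloxy)phenyl]-4,4-dimethylcyclobut-1-en-1-yl trifluoromethanesulfonate | O=S(=O)(OC1=C[C@H](c2ccc(OC(=O)C(C)(C)C)c(OC(=O)C(C)(C)C)c2)C1(C)C)C(F)(F)F | intermediate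
17 | (3S)-3-[3,4-bis(pivaloyloxy)phenyl]-4,4-dimethylcyclobut-1-ene | C1=C[C@H](c2ccc(OC(=O)C(C)(C)C)c(OC(=O)C(C)(C)C)c2)C1(C)C | intermediate
18 | cyclobutylpalladium bromide from syn-arylpalladation (chromanone aryl and palladium cis, both trans to the catechol aryl; phosphine ligand omitted) | COc1cc2OC(C)(C)CC(=O)c2c(c1C)[C@@H]1[C@H]([Pd]Br)C(C)(C)[C@H]1c1ccc(OC(=O)C(C)(C)C)c(OC(=O)C(C)(C)C)c1 | intermediate
19 | six-membered palladacycle (palladium bound to the benzylic CH2 and to the cyclobutane carbon next to CMe2; phosphine ligand omitted) | COc1cc2c(c3c1C[Pd][C@H]1[C@@H]3[C@H](c3ccc(OC(=O)C(C)(C)C)c(OC(=O)C(C)(C)C)c3)C1(C)C)C(=O)CC(C)(C)O2 | intermediate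
20 | annulated chromanone bis-pivalate: cis-fused cyclobuta-indane on the chromanone arene, ring-fusion hydrogens cis, catechol-derived aryl trans to the arene bond at the neighbouring ring-fusion carbon (aryl-bearing carbon S, arene-bound ring-fusion carbon R, CH2-bound ring-fusion carbon S) | COc1cc2c(c3c1C[C@H]1[C@@H]3[C@H](c3ccc(OC(=O)C(C)(C)C)c(OC(=O)C(C)(C)C)c3)C1(C)C)C(=O)CC(C)(C)O2 | intermediate
21 | chromanol: the 4-hydroxychroman with free catechol (mixture of epimers at the carbinol carbon) | COc1cc2c(c3c1C[C@H]1[C@@H]3[C@H](c3ccc(O)c(O)c3)C1(C)C)C(O)CC(C)(C)O2 | intermediate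
22 | CNP0207533.1: 2,2-dimethyl-2H-chromene fused to the cis-cyclobuta-indane, methoxy group on the arene, 3,4-dihydroxyphenyl on the cyclobutane, configuration as in 20 | COc1cc2c(c3c1C[C@H]1[C@@H]3[C@H](c3ccc(O)c(O)c3)C1(C)C)C=CC(C)(C)O2 | target

**Totals.** Total step count: 10. Longest linear sequence: 7 steps (steps 3, 4, 6, 7, 8, 9, 10 from 3,4-dihydroxybenzaldehyde).

**Steps most likely to fail**

Step 9. What may go wrong: the cyclobutylpalladium intermediate may not cleave the methyl C–H bond before the cyclobutene is consumed by thermal conrotatory ring opening, or insertion with the opposite regiochemistry may end in β-hydride elimination. The fallback uses only known reactions, sets out from triflate 16 and returns to the route at 20; it closes the five-membered ring stepwise, so it needs neither C–H activation nor a heated free cyclobutene. Alkoxycarbonylation of 16 (Pd(OAc)2, dppp, CO, BnOH, Et3N, DMF) would give benzyl (3R)-3-[3,4-bis(pivaloyloxy)phenyl]-4,4-dimethylcyclobut-1-ene-1-carboxylate F1. Rhodium-catalysed conjugate addition of commercial 3,5-dimethoxyphenylboronic acid ([Rh(cod)OH]2, dioxane/H2O, 50 °C), a reaction established for cyclobutene-1-carboxylates, should deliver the aryl group anti to the resident aryl group. Protonation of the rhodium enolate on the face away from the new aryl group should then give benzyl 2-(3,5-dimethoxyphenyl)-3-[3,4-bis(pivaloyloxy)phenyl]-4,4-dimethylcyclobutane-1-carboxylate F2 (aryl groups trans, ester cis to the dimethoxyphenyl group). Hydrogenolysis (H2, Pd/C, EtOAc) frees 2-(3,5-dimethoxyphenyl)-3-[3,4-bis(pivaloyloxy)phenyl]-4,4-dimethylcyclobutane-1-carboxylic acid F3. (COCl)2 with catalytic DMF and then SnCl4 should close the cis-fused dimethoxy indanone F4 by Friedel–Crafts acylation at the arene position ortho and para to the two methoxy groups. Et3SiH in TFA removes the ketone oxygen to give the dimethoxy indane F5. The acylation, demethylation and oxa-Michael sequence of step 2 (3, AlCl3) then builds the chromanone ring on F5 and gives 20.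

Step 6. What may go wrong: poor facial discrimination by the auxiliary, leaving the cyclobutanone with low enantiomeric purity. The fallback sets out from styrene 9 and returns at 15. The same [2+2] cycloaddition with the achiral keteniminium salt from commercial N,N-dimethyl-2-methylpropanamide (Tf2O, collidine, then aqueous hydrolysis) would give racemic 3-[3,4-bis(pivaloyloxy)phenyl]-2,2-dimethylcyclobutan-1-one F6. Preparative supercritical-fluid chromatography on a chiral stationary phase then separates 15 from the unwanted (3S)-3-[3,4-bis(pivaloyloxy)phenyl]-2,2-dimethylcyclobutan-1-one F7.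

Step 2. What may go wrong: the tandem sequence may stall or divert, through conjugate addition of chloride or of a second arene to the enone or through incomplete ortho-demethylation and ring closure. The fallback sets out from 2 and returns at 6. Friedel–Crafts acetylation with AcCl and AlCl3, with the same chelation-driven ortho-demethylation, would give 1-(2-bromo-6-hydroxy-4-methoxy-3-methylphenyl)ethan-1-one F8. Kabbe condensation of F8 with acetone and pyrrolidine (EtOH, reflux) then forms the 2,2-dimethylchroman-4-one 6 by aldol condensation and oxa-Michael closure, with no free enone exposed to the Lewis acid.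

**Further compounds**

F1 | step 9 | benzyl (3R)-3-[3,4-bis(pivaloyloxy)phenyl]-4,4-dimethylcyclobut-1-ene-1-carboxylate | O=C(OCc1ccccc1)C1=C[C@H](c2ccc(OC(=O)C(C)(C)C)c(OC(=O)C(C)(C)C)c2)C1(C)C
F2 | step 9 | benzyl 2-(3,5-dimethoxyphenyl)-3-[3,4-bis(pivaloyloxy)phenyl]-4,4-dimethylcyclobutane-1-carboxylate (aryl groups trans, ester cis to the dimethoxyphenyl group) | O=C(OCc1ccccc1)[C@H]1[C@@H](c2cc(OC)cc(OC)c2)[C@H](c2ccc(OC(=O)C(C)(C)C)c(OC(=O)C(C)(C)C)c2)C1(C)C
F3 | step 9 | 2-(3,5-dimethoxyphenyl)-3-[3,4-bis(pivaloyloxy)phenyl]-4,4-dimethylcyclobutane-1-carboxylic acid (same configuration as F2) | OC(=O)[C@H]1[C@@H](c2cc(OC)cc(OC)c2)[C@H](c2ccc(OC(=O)C(C)(C)C)c(OC(=O)C(C)(C)C)c2)C1(C)C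
F4 | step 9 | cis-fused dimethoxy indanone (ketone at the future benzylic CH2, cyclobutane as in 20, catechol as bis-pivalate) | COc1cc(OC)cc2c1C(=O)[C@H]1[C@@H]2[C@H](c2ccc(OC(=O)C(C)(C)C)c(OC(=O)C(C)(C)C)c2)C1(C)C
F5 | step 9 | cis-fused dimethoxy indane (F4 with CH2 in place of C=O) | COc1cc(OC)cc2c1C[C@H]1[C@@H]2[C@H](c2ccc(OC(=O)C(C)(C)C)c(OC(=O)C(C)(C)C)c2)C1(C)C
F6 | step 6 | racemic 3-[3,4-bis(pivaloyloxy)phenyl]-2,2-dimethylcyclobutan-1-one | O=C1CC(c2ccc(OC(=O)C(C)(C)C)c(OC(=O)C(C)(C)C)c2)C1(C)C
F7 | step 6 | (3S)-3-[3,4-bis(pivaloyloxy)phenyl]-2,2-dimethylcyclobutan-1-one (unwanted enantiomer, removed) | O=C1C[C@@H](c2ccc(OC(=O)C(C)(C)C)c(OC(=O)C(C)(C)C)c2)C1(C)C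
F8 | step 2 | 1-(2-bromo-6-hydroxy-4-methoxy-3-methylphenyl)ethan-1-one | CC(=O)c1c(O)cc(OC)c(C)c1Br
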